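**Plan**

- Retrosynthetic cuts: first the ester C–O bond (linoleic acid off), then the C5–C6 sp–sp bond of the diyne, and last, together, the C11–C12 bond and the C9–O bond of the oxirane.
- Enabling feature: counted from the vinyl CH2, C7–C11 (alkyne carbon, CH2, the two oxirane CH carbons, the first CH2 of the heptyl chain) is C1–C5 of 2-deoxy-D-ribose. The sugar's erythro 3,4-diol corresponds to the trans C9–O–C10 oxirane once C9 alone is inverted.
- Forward, fragment A: the sugar is alkynylated, tosylated at the primary hydroxyl, closed to the terminal epoxide and mesylated at C9. A hexyl copper reagent then opens the terminal epoxide and the freed C10 oxygen closes the only ring of the target.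
- Forward, fragment B: acrolein and a silylacetylene give the C1–C5 enynol, which is resolved by lipase and converted to its bromoalkyne. Fragments A and B are joined at C5–C6 and the linoleate is attached last.
- Stereochemistry: C10 is sugar C4 untouched; C9 is sugar C3 inverted once by SN2; C3 comes from the enzymatic resolution; both Z alkenes are bought with linoleic acid.

Key step: step 5

Remark: the target is read as 3S with a trans (9R,10R) oxirane. The lipase in step 7 is assumed to follow the Kazlauskas rule with trimethylsilylethynyl as the large and vinyl as the medium group, so the (R)-alcohol is acylated and the (S)-alcohol is left; the sense would be confirmed by Mosher ester analysis before step 8.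

**Route**

Step 1
Reactants: 1 2-deoxy-D-ribose
Product: 2 (2R,3S)-hex-5-yne-1,2,3-triol
Conditions: dimethyl (1-diazo-2-oxopropyl)phosphonate, K2CO3, MeOH, rt → 50 °C
Reagents that add atoms: dimethyl (1-diazo-2-oxopropyl)phosphonate, CC(=O)C(=[N+]=[N-])P(=O)(OC)OC
Why: Ohira–Bestmann (Seyferth–Gilbert) homologation of the lactol through its open-chain aldehyde should turn C1 of the sugar into the internal alkyne carbon and add one terminal carbon, without touching either carbinol stereocentre.

Step 2
Reactants: 2 (2R,3S)-hex-5-yne-1,2,3-triol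
Product: 3 (2R,3S)-2,3-dihydroxyhex-5-yn-1-yl 4-methylbenzenesulfonate
Conditions: TsCl (1.05 equiv), Bu2SnO (2 mol %), Et3N, CH2Cl2/MeCN, 0 °C → rt
Reagents that add atoms: 4-methylbenzenesulfonyl chloride, Cc1ccc(cc1)S(Cl)(=O)=O
Why: Tin-catalysed regioselective sulfonylation of a terminal 1,2-diol (Martinelli conditions) should deliver the tosyl group to the primary oxygen far faster than to either secondary hydroxyl.

Step 3
Reactants: 3 (2R,3S)-2,3-dihydroxyhex-5-yn-1-yl 4-methylbenzenesulfonate
Product: 4 (S)-1-[(R)-oxiran-2-yl]but-3-yn-1-ol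
Conditions: K2CO3, MeOH, 0 °C, short reaction time
Reagents that add atoms: none
Why: Intramolecular Williamson etherification (3-exo-tet) by the hydroxyl next to the primary tosylate should close the terminal epoxide without breaking a bond at either stereocentre, the cold and brief base contact limiting Payne migration and methanolysis.

Step 4
Reactants: 4 (S)-1-[(R)-oxiran-2-yl]but-3-yn-1-ol
Product: 5 (S)-1-[(R)-oxiran-2-yl]but-3-yn-1-yl methanesulfonate
Conditions: MsCl, Et3N, CH2Cl2, −20 → 0 °C
Reagents that add atoms: methanesulfonyl chloride, CS(Cl)(=O)=O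
Why: Standard O-sulfonylation of a secondary alcohol leaves the C–O bond intact, so the S carbinol should become the S mesylate that is displaced in the next step.

Step 5
Reactants: 5 (S)-1-[(R)-oxiran-2-yl]but-3-yn-1-yl methanesulfonate; 6 hexylmagnesium bromide
Product: 8 (2R,3R)-2-heptyl-3-(prop-2-yn-1-yl)oxirane, via ring-opened hydroxy mesylate 7 (not isolated)
Conditions: n-C6H13MgBr (2.5 equiv), CuI (10 mol %), THF, −40 → −10 °C; then MeOH, K2CO3, 0 °C → rt, same flask
Reagents that add atoms: none
Why: Under CuI catalysis the hexyl group passes from magnesium to a monovalent organocopper species that opens the monosubstituted oxirane of 5 by SN2 attack at its CH2 carbon, which forms the C11–C12 bond and leaves an alkoxide on C10 (intermediate 7). That oxygen, next to the C9 mesylate, then displaces it from the rear in a 3-exo-tet closure that forms the C9–O bond and the oxirane ring; because the magnesium alkoxide is sluggish, methanol and K2CO3 are added to the same flask to drive the closure to completion. The closest known reaction type is the copper-catalysed Grignard opening of terminal epoxides carrying a vicinal sulfonate, with base closure to the transposed epoxide, as practised on carbohydrate- and tartrate-derived epoxy sulfonates. No stereocentre is made from a prochiral atom: C10 keeps the configuration of sugar C4 because its C–O bond is never broken, and C9 is inverted once in the intramolecular SN2 step, so the erythro (S,R) pattern of 5 should be translated stereospecifically into the trans (9R,10R) oxirane. The step needs attack at the terminal epoxide carbon in preference to the internal epoxide carbon and the secondary mesylate carbon, which is secured by the steric bias of the monosubstituted oxirane, the low temperature and the soft copper nucleophile; the acidic alkyne C–H is allowed for with one sacrificial equivalent of 6.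

Step 6
Reactants: 9 acrolein; 10 ethynyltrimethylsilane
Product: 12 rac-5-(trimethylsilyl)pent-1-en-4-yn-3-ol, via lithium (trimethylsilyl)acetylide 11 (not isolated)
Conditions: n-BuLi, THF, −78 °C; then acrolein, −78 °C; aq. NH4Cl
Reagents that add atoms: none
Why: A hard lithium acetylide should add 1,2 to the enal carbonyl at low temperature, giving the racemic vinyl alkynyl carbinol.

Step 7
Reactants: 12 rac-5-(trimethylsilyl)pent-1-en-4-yn-3-ol
Product: 13 (S)-5-(trimethylsilyl)pent-1-en-4-yn-3-ol
Conditions: Amano lipase AK (Pseudomonas fluorescens), vinyl acetate, hexane, 4 Å molecular sieves, 30 °C, run slightly past half conversion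
Reagents that add atoms: none
Why: Lipase-catalysed kinetic resolution by irreversible transesterification should acylate the (R)-carbinol and leave the (S)-alcohol in high enantiomeric purity, which sets C3 of the target.

Step 8
Reactants: 13 (S)-5-(trimethylsilyl)pent-1-en-4-yn-3-ol
Product: 14 (S)-5-bromopent-1-en-4-yn-3-ol
Conditions: NBS, AgNO3 (10 mol %), acetone, rt, dark; used at once as a solution
Reagents that add atoms: N-bromosuccinimide, O=C1CCC(=O)N1Br
Why: Silver-catalysed bromodesilylation of an alkynylsilane should replace silicon by bromine at the alkyne terminus much faster than NBS touches the vinyl group or the carbinol, and the stereocentre is not involved.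

Step 9
Reactants: 8 (2R,3R)-2-heptyl-3-(prop-2-yn-1-yl)oxirane; 14 (S)-5-bromopent-1-en-4-yn-3-ol
Product: 15 (S)-8-[(2R,3R)-3-heptyloxiran-2-yl]oct-1-ene-4,6-diyn-3-ol
Conditions: CuCl (10 mol %), NH2OH·HCl, 30% aq. n-BuNH2, Et2O, 0 °C, slow addition of 14
Reagents that add atoms: none
Why: Cadiot–Chodkiewicz heterocoupling of the copper acetylide of 8 with bromoalkyne 14 should form the C5–C6 bond of the unsymmetrical 1,3-diyne, hydroxylamine keeping copper monovalent against Glaser homocoupling and the cold, brief amine contact sparing the disubstituted oxirane.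

Step 10
Reactants: 15 (S)-8-[(2R,3R)-3-heptyloxiran-2-yl]oct-1-ene-4,6-diyn-3-ol; 16 linoleic acid
Product: 17 (S)-8-[(2R,3R)-3-heptyloxiran-2-yl]oct-1-ene-4,6-diyn-3-yl (9Z,12Z)-octadeca-9,12-dienoate (CNP0285672.1)
Conditions: DCC, DMAP (cat.), CH2Cl2, 0 °C → rt, argon, dark
Reagents that add atoms: none
Why: Steglich esterification (carbodiimide activation with DMAP acyl transfer) should acylate the secondary alcohol without breaking its C–O bond, so C3 stays S, and the neutral, cold conditions should spare the oxirane, the diyne and the skipped (Z,Z)-diene.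

**Compound list**

1 | 2-deoxy-D-ribose (drawn open-chain; used as the lactol) | O=CC[C@H](O)[C@H](O)CO | starting material
2 | (2R,3S)-hex-5-yne-1,2,3-triol | C#CC[C@H](O)[C@H](O)CO | intermediate
3 | (2R,3S)-2,3-dihydroxyhex-5-yn-1-yl 4-methylbenzenesulfonate | C#CC[C@H](O)[C@H](O)COS(=O)(=O)c1ccc(C)cc1 | intermediate
4 | (S)-1-[(R)-oxiran-2-yl]but-3-yn-1-ol | C#CC[C@H](O)[C@H]1CO1 | intermediate
5 | (S)-1-[(R)-oxiran-2-yl]but-3-yn-1-yl methanesulfonate | C#CC[C@H](OS(C)(=O)=O)[C@H]1CO1 | intermediate
6 | hexylmagnesium bromide | CCCCCC[Mg]Br | starting material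
7 | (4S,5R)-5-hydroxydodec-1-yn-4-yl methanesulfonate (formed as its magnesium alkoxide, not isolated) | C#CC[C@H](OS(C)(=O)=O)[C@H](O)CCCCCCC | intermediate
8 | (2R,3R)-2-heptyl-3-(prop-2-yn-1-yl)oxirane | C#CC[C@H]1O[C@@H]1CCCCCCC | intermediate
9 | acrolein | C=CC=O | starting material
10 | ethynyltrimethylsilane | C#C[Si](C)(C)C | starting material
11 | lithium (trimethylsilyl)acetylide (not isolated) | [Li]C#C[Si](C)(C)C | intermediate
12 | rac-5-(trimethylsilyl)pent-1-en-4-yn-3-ol | C=CC(O)C#C[Si](C)(C)C | intermediate
13 | (S)-5-(trimethylsilyl)pent-1-en-4-yn-3-ol | C=C[C@H](O)C#C[Si](C)(C)C | intermediate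
14 | (S)-5-bromopent-1-en-4-yn-3-ol | C=C[C@H](O)C#CBr | intermediate
15 | (S)-8-[(2R,3R)-3-heptyloxiran-2-yl]oct-1-ene-4,6-diyn-3-ol | C=C[C@H](O)C#CC#CC[C@H]1O[C@@H]1CCCCCCC | intermediate
16 | linoleic acid, (9Z,12Z)-octadeca-9,12-dienoic acid | CCCCC/C=C\C/C=C\CCCCCCCC(=O)O | starting material
17 | (S)-8-[(2R,3R)-3-heptyloxiran-2-yl]oct-1-ene-4,6-diyn-3-yl (9Z,12Z)-octadeca-9,12-dienoate | C=C[C@@H](C#CC#CC[C@H]1O[C@@H]1CCCCCCC)OC(=O)CCCCCCC/C=C\C/C=C\CCCCC | target

**Count and risks**

Total step count: 10. Longest linear sequence: 7 steps (steps 1, 2, 3, 4, 5, 9, 10).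

Step 5. Bromide from the Schlenk equilibrium may open the terminal epoxide in competition with hexyl transfer. The organometallic may also attack or eliminate the homopropargylic mesylate, and the closure may stall at the alkoxide stage. The fallback reverses the order of events so that the ring closes first and the hexyl group is attached to a primary triflate. It sets out from triol 2 and returns at 8.
- The terminal 1,2-diol of 2 would be masked (2,2-dimethoxypropane, camphorsulfonic acid, acetone) as (S)-1-[(R)-2,2-dimethyl-1,3-dioxolan-4-yl]but-3-yn-1-ol F1.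
- Mesylation (MsCl, Et3N) would give (S)-1-[(R)-2,2-dimethyl-1,3-dioxolan-4-yl]but-3-yn-1-yl methanesulfonate F2.
- Aqueous acetic acid would free (2R,3S)-1,2-dihydroxyhex-5-yn-3-yl methanesulfonate F3.
- K2CO3 in methanol would let the C10 oxygen displace the C9 mesylate with the same inversion, giving [(2R,3R)-3-(prop-2-yn-1-yl)oxiran-2-yl]methanol F4.
- Tf2O and 2,6-lutidine at −78 °C would give [(2R,3R)-3-(prop-2-yn-1-yl)oxiran-2-yl]methyl trifluoromethanesulfonate F5.
- Copper-catalysed coupling of this triflate with hexylmagnesium bromide 6 (CuBr cat., Et2O, −78 °C) would form C11–C12 and give 8.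

Step 1. The free sugar offers only a small share of open-chain aldehyde, and under basic methanol β-elimination of the C3 hydroxyl or retro-aldol cleavage may outrun the alkynylation. The fallback ties up the 3,4-diol first. It sets out from 1 and returns at 2.
- 2-Methoxypropene and pyridinium p-toluenesulfonate would give 3,4-O-isopropylidene-2-deoxy-D-ribopyranose F6, a lactol with no free β-hydroxyl.
- Ohira–Bestmann alkynylation would give [(4R,5S)-2,2-dimethyl-5-(prop-2-yn-1-yl)-1,3-dioxolan-4-yl]methanol F7.
- Aqueous acetic acid would remove the acetonide and give 2.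

Step 9. The small bromo enynol may decompose or homocouple under the copper/amine conditions before it cross-couples. The fallback reverses the roles of the partners. It sets out from 8 and 13 and returns at 15.
- Bromination of 8 (NBS, AgNO3 cat., acetone) would give the more robust (2R,3R)-2-(3-bromoprop-2-yn-1-yl)-3-heptyloxirane F8.
- Desilylation of 13 (K2CO3, MeOH) would give (S)-pent-1-en-4-yn-3-ol F9.
- Cadiot–Chodkiewicz coupling of F8 with F9 would give 15.

**Further compounds**

F1 | step 5 | (S)-1-[(R)-2,2-dimethyl-1,3-dioxolan-4-yl]but-3-yn-1-ol | C#CC[C@H](O)[C@H]1COC(C)(C)O1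
F2 | step 5 | (S)-1-[(R)-2,2-dimethyl-1,3-dioxolan-4-yl]but-3-yn-1-yl methanesulfonate | C#CC[C@H](OS(C)(=O)=O)[C@H]1COC(C)(C)O1
F3 | step 5 | (2R,3S)-1,2-dihydroxyhex-5-yn-3-yl methanesulfonate | C#CC[C@H](OS(C)(=O)=O)[C@H](O)CO
F4 | step 5 | [(2R,3R)-3-(prop-2-yn-1-yl)oxiran-2-yl]methanol | C#CC[C@H]1O[C@@H]1CO
F5 | step 5 | [(2R,3R)-3-(prop-2-yn-1-yl)oxiran-2-yl]methyl trifluoromethanesulfonate | C#CC[C@H]1O[C@@H]1COS(=O)(=O)C(F)(F)F
F6 | step 1 | 3,4-O-isopropylidene-2-deoxy-D-ribopyranose (anomeric mixture) | OC1C[C@@H]2OC(C)(C)O[C@@H]2CO1
F7 | step 1 | [(4R,5S)-2,2-dimethyl-5-(prop-2-yn-1-yl)-1,3-dioxolan-4-yl]methanol | C#CC[C@@H]1OC(C)(C)O[C@@H]1CO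
F8 | step 9 | (2R,3R)-2-(3-bromoprop-2-yn-1-yl)-3-heptyloxirane | BrC#CC[C@H]1O[C@@H]1CCCCCCC
F9 | step 9 | (S)-pent-1-en-4-yn-3-ol | C=C[C@H](O)C#C
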